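# Synthesis plan for CNP0220272.2 (bis-ent-labdane, C40H56O8)

## The problem

1. Target 11 is an unsymmetrical dimer of two ent-labdanes joined by one bond, C15–C12'. Labdane numbering is used: unprimed atoms belong to the half whose E-alkene C11=C12 is conjugated with the butenolide ring O–C15–C14=C13–C16, and primed atoms to the half whose butenolide ring O–C15'–C14'=C13'–C16' hangs on C12'.
2. Ten of the twelve stereocentres are one set written twice. C3, C4, C5, C9 and C10 of each trans-decalin, with the exocyclic methylene C8=C17, the equatorial C3 hydroxyl and the axial C19 hydroxymethyl, coincide atom for atom with andrographolide (1).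
3. The unsolved part is the pair C15 (R) / C12' (S). These are two adjacent tertiary centres on a freely rotating bond between two bulky halves, too far from C9 and C9' for the decalins to control them, so they must be set in the bond-forming event itself.
4. C15 is also the γ-carbon of a dienyl butenolide and is epimerised by base through the furanolate, so everything that follows its creation has to be neutral or acidic.
5. The two 1,1-disubstituted alkenes exclude hydrogenation, hydroboration, ozone and strong acid, the two unsaturated lactones exclude hard nucleophiles and most hydride reagents, and four hydroxyls need masking.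
6. The feature that makes the key step possible is twofold: the segment C12'(–C15)–C13'=C14' of the primed butenolide is the 1,3-transposed form of the allylic alcohol C12=C13–C14(OH) of 1, and C15 is flanked by C14, a ring carbon that can carry an oxygen (tetronic acid level) and lose it again.
7. An ether C14'–O–C14 therefore lines up the six atoms C15=C14–O–C14'–C13'=C12' once the unprimed ring is aromatised to a furan, and a [3,3] shift turns one sacrificial stereocentre (C14') into both junction centres.

## Retrosynthesis

**11 ⇒ 10.** Only the C3–O and C19–O bonds to two isopropylidene carbons are cut.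
- An acetonide is preferred to esters or silyl ethers because it forms on the 1,3-diol of 1 alone and leaves C14–OH free.
- It offers no acidic or nucleophilic site, and it falls off in aqueous acetic acid, a medium in which C15 cannot epimerise.
- 10 has the same skeleton as 11 but no free hydroxyl. The forward reaction only has to spare the C8=C17 alkenes.

**10 ⇒ 9 ⇒ 8.** The C14–H bond is exchanged for C14–O, giving triflate 9 and then tetronic acid 8.
- This adds an atom in the retrosynthetic sense, which pays for two reasons. The enol oxygen on C14 is the only position next to C15 from which a tether can reach the primed half. A 5-substituted tetronic acid also holds its C5 (here C15) configuration far better than the dienyl butenolide does.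
- Oxygen on C13 or C16 would not place C15 at the end of a six-atom array.
- The forward reactions are sulfonylation and palladium-catalysed hydride transfer. They must remove this one oxygen without base strong enough to reach C15–H.

**8 ⇒ 5 (through 7 and 6).** The C15–C12' bond is cut, the C14'–O bond is re-formed, and the alkene goes back from C13'=C14' to C12'=C13'.
- Cuts at C12'–C13', C11'–C12' or C12–C13 would leave the C15/C12' pair inside one fragment, still to be made.
- Only the cut at C15–C12' gives two C20 halves that both map on 1.
- Ether 5 has one junction stereocentre (C14') in place of two, no C–C bond between the halves, and is an isomer of 8.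
- The forward reaction is a dearomative Claisen shift of silyloxyfuran 6. It must be suprafacial (C12'), chair-like (C15) and directed to C15, not C13.

**5 ⇒ 2 + 4.** The sp3 bond C14'–O is cut, not the sp2 bond O–C14.
- In 1 the C14 hydroxyl stands on the face of the C12=C13 plane opposite to the one on which C15 sits in 11. A suprafacial shift therefore needs the 14'-epimer.
- Displacement at C14' supplies this inversion in the coupling step itself.
- Alcohol 2 and tetronic acid 4 are C23 compounds, one and two steps from 1.
- The forward Mitsunobu reaction must prefer O14 of 4 and direct substitution over allylic attack or elimination.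

**4 ⇒ 2 (through 3) ⇒ 1.** No C–C bond is cut.
- 4 is the enol tautomer of the 14-ketone 3 of 2, so one oxidation creates both the C11=C12 alkene of the unprimed half and the acidic OH for the coupling.
- 2 is the acetonide of 1. Both halves thus come from one intermediate.
- All ten decalin stereocentres are bought with 1 rather than built twice.

## Roads not taken

**Alternative 1:** This is the most obvious cut, C15–C12' between two free molecules.
- The forward key step is a Lewis-acid-promoted vinylogous Mukaiyama–Michael addition of silyloxyfuran A1 to C12' of triacetate A2, with loss of the C14' acetate, to give tetraacetate A3.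
- The step count is similar, but control is missing. The two faces of the flat furan A1 differ only through C9, five bonds away.
- The face of C12' depends on whether acetate leaves in concert with attack or after it.
- A2 readily loses acetic acid toward C11', and A1 can also react at C13.
- Up to four junction isomers must be expected. In the chosen plan the tether fixes the C12' face and reduces C15 to one chair/boat choice.

**Alternative 2:** The same bond is cut, with the halves tied through a carbonate.
- The forward key step is ionisation of the mixed dienol carbonate A4 by zerovalent palladium, loss of CO2 and recombination of the ion pair to 10.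
- Ionisation and outer-sphere attack each invert, so the (14'R) series is needed here too and must be made in extra steps.
- The allyl complex carries two secondary termini (C12', C14') and can equilibrate its faces.
- Butenolide dienolates are usually allylated at the α-carbon (C13) in such reactions. The Cope shift that would then move the allyl group to C15 transposes it again and ends at C14'.
- The tether is lost before the C–C bond forms, so it controls nothing at C15.

**Alternative 3:** The sp2–sp2 bond C12–C13 is cut.
- The forward key step is a Stille coupling of vinyl iodide A5 with stannylbutenolide A6 to give 10.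
- The coupling itself is safe, but A6 still contains the whole C15/C12' problem.
- A5 requires cutting C13–C16 off a molecule of 1 only to rebuild the same ring on the other fragment.
- The route becomes roughly twice as long, and the hard bond is merely postponed.

Key step: step 4

Assumption: andrographolide (1), a bulk plant isolate listed by the usual catalogue suppliers, is taken as the commercial starting material. Its C3, C4, C5, C9 and C10 configurations were compared with both halves of the target SMILES and coincide.

## Route

Step 1
Reactants: 1 andrographolide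
Product: 2 3,19-O-isopropylideneandrographolide
Conditions: 2,2-dimethoxypropane, PPTS (cat.), toluene–DMSO, 80 °C
Reagents that add atoms: 2,2-dimethoxypropane COC(C)(C)OC
Why: Acid-catalysed transacetalisation: only the equatorial C3–OH and the axial C19–OH can share a six-membered 1,3-dioxane, so the allylic C14–OH stays free. No stereocentre is touched.

Step 2
Reactants: 2 3,19-O-isopropylideneandrographolide (one portion)
Product: 4 (11E)-14-hydroxy-3,19-O-isopropylidene-ent-labda-8(17),11,13-trien-16,15-olide (3-alkenyltetronic acid), via alkylidene dione 3 (not isolated)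
Conditions: DMP (1.05 equiv), CH2Cl2, 0 °C; then Et3N (cat.), 0 °C
Reagents that add atoms: none
Why: Hypervalent-iodine oxidation of the allylic C14 carbinol is near neutral and spares C8=C17 and the acetonide. The 3-alkylidenefuran-2,4-dione 3 has very acidic C11 protons (vinylogous 1,3-dicarbonyl), so a trace of amine should move it to the conjugated enol 4, the normal form of tetronic acids. The new C11=C12 alkene should be E because decalin and ring avoid each other, and C9 is not touched.

Step 3
Reactants: 2 3,19-O-isopropylideneandrographolide; 4 3-alkenyltetronic acid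
Product: 5 (14'R)-allyl tetronate ether (O14 of 4 bound to C14' of the skeleton of 2, 12'E)
Conditions: PPh3, DIAD, THF, 0 °C (betaine preformed), then 4, then 2, 0 to 23 °C
Reagents that add atoms: none
Why: Mitsunobu reaction: tetronic acids are as acidic as carboxylic acids and are known to be alkylated at O4 (here O14) under these conditions, and C14 of 3,19-protected andrographolide is a known Mitsunobu site. SN2 displacement inverts C14' from S to R, which places the tether oxygen on the face of C12'=C13' from which C15 must arrive.

Step 4
Reactants: 5 (14'R)-allyl tetronate ether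
Product: 8 (12'S,15S)-14-hydroxy bis-acetonide (C15–C12'-linked tetronic acid), via silyloxyfuran 6 (not isolated), via silyl furanone 7 (not isolated)
Conditions: TMSOTf (1.2 equiv), Et3N (2.5 equiv), CH2Cl2 (0.005 M), −78 to 40 °C; then aq. AcOH/NaOAc buffer (pH 5), 0 °C
Reagents that add atoms: none
Why: Proposed new method: TMSOTf silylates the most Lewis-basic carbonyl of 5, the push-pull C16=O of the tetronate, and Et3N then removes a C15 proton, so that the unprimed ring aromatises to the 2-silyloxy-4-alkoxyfuran 6, in which C15=C14–O–C14'–C13'=C12' is an allyl vinyl ether of matched polarity (C15 is the nucleophilic position 5 of a 2-silyloxyfuran, C12' the β-carbon of an alkylidene lactone). A dearomative [3,3]-sigmatropic (Claisen) shift makes C15–C12', breaks C14'–O and moves the alkene to C13'=C14', giving 7, which the buffer hydrolyses to 8; no ring of the product is closed, the only cycle being the six-membered transition state. The closest known reaction types are the aromatic Claisen rearrangement of 3-allyloxy five-membered heteroarenes, the ester-enolate Claisen rearrangement of 2-alkylidenecyclopentyl esters used to set vicinal steroid side-chain centres, and the addition–elimination of nucleophiles at C12 of 14-O-acylandrographolides; the shift should be easy because 3-hydroxyfurans prefer the 3(2H)-furanone form, so little aromaticity is lost, and because an acceptor on the central allyl carbon (C16' on C13') accelerates Claisen shifts. C12' is controlled by C14': the shift is suprafacial, so C15 arrives on the face of C12'=C13' that carries the C14'–O bond, which for the (14'R)-ether and the fixed alkene geometry (C11' cis to C14') gives 12'S. C15 is controlled by the shape of the transition state alone, since the furan locks the enol-ether geometry (ring oxygen trans to the tether oxygen): the chair, staggered about the forming bond with donor and acceptor double bonds synclinal, gives the arrangement of the target (descriptor 15S in 8 because C14 now outranks C12'), whereas the boat eclipses the two fully substituted central atoms C14 and C13' and stacks the two rings. Site selectivity is secured by bond localisation, as the tether oxygen sits on the C14=C15 double bond of 6 and a shift to C13 has no closed-shell product. Chemoselectivity needs furan formation to outrun amine-induced 1,4-elimination of the tetronate (loss of a C11' proton), which the gain in aromaticity and the low temperature favour, and a silyl rather than a metal furanolate is used so that no cation can bridge the two lactone carbonyl oxygens, a contact open only to the boat. High dilution suppresses the intermolecular Michael pathway.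

Step 5
Reactants: 8 (12'S,15S)-14-hydroxy bis-acetonide
Product: 9 (12'S,15S)-14-trifluoromethanesulfonyloxy bis-acetonide
Conditions: Tf2O, iPr2NEt, CH2Cl2, −78 °C
Reagents that add atoms: trifluoromethanesulfonic anhydride O=S(=O)(OS(=O)(=O)C(F)(F)F)C(F)(F)F
Why: O-Sulfonylation of a tetronic acid gives the conjugated 4-triflyloxybutenolide, a known class of coupling partners. The hindered amine at −78 °C should not reach C15–H, so no stereocentre changes.

Step 6
Reactants: 9 14-triflate
Product: 10 (12'S,15R)-3,19:3',19'-bis-O-isopropylidene derivative of the target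
Conditions: Pd(PPh3)4 (5 mol %), LiCl, Bu3SnH (slow addition, 1.05 equiv), THF, 23 °C
Reagents that add atoms: none
Why: Palladium-catalysed hydride transfer to a vinyl triflate (tin-hydride variant of the Stille reaction): zerovalent palladium inserts into the electron-poor C14–O bond, chloride and then hydride replace triflate, and reductive elimination leaves C14–H. The medium is neutral, so C15 is not at risk (15R by change of priorities only), and unactivated 1,1-disubstituted alkenes do not react.

Step 7
Reactants: 10 bis-acetonide
Product: 11 target CNP0220272.2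
Conditions: AcOH–H2O (7:3), 23 °C
Reagents that add atoms: none
Why: Mild acid hydrolysis of both 1,3-dioxanes is the standard release of the 3,19-diol in this series. The exocyclic alkenes, the diene and both butenolides tolerate it, and an acidic medium cannot epimerise C15.

## Compound list

1 | andrographolide (12E,14S) | C=C1CC[C@@H]2[C@](C)(CO)[C@H](O)CC[C@@]2(C)[C@@H]1C/C=C1/C(=O)OC[C@H]1O | starting material
2 | 3,19-O-isopropylideneandrographolide (12E,14S) | C=C1CC[C@@H]2[C@]3(C)COC(C)(C)O[C@@H]3CC[C@@]2(C)[C@@H]1C/C=C1/C(=O)OC[C@H]1O | intermediate
3 | 14-dehydro-3,19-O-isopropylideneandrographolide, (12E)-3-alkylidenefuran-2,4-dione form | C=C1CC[C@@H]2[C@]3(C)COC(C)(C)O[C@@H]3CC[C@@]2(C)[C@@H]1C/C=C1/C(=O)OCC1=O | intermediate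
4 | (11E)-14-hydroxy-3,19-O-isopropylidene-ent-labda-8(17),11,13-trien-16,15-olide (3-alkenyltetronic acid) | C=C1CC[C@@H]2[C@]3(C)COC(C)(C)O[C@@H]3CC[C@@]2(C)[C@@H]1/C=C/C1=C(O)COC1=O | intermediate
5 | (14'R)-allyl tetronate ether, O14 of 4 on inverted C14' of the skeleton of 2, 11E,12'E | C=C1CC[C@@H]2[C@]3(C)COC(C)(C)O[C@@H]3CC[C@@]2(C)[C@@H]1/C=C/C1=C(O[C@H]2COC(=O)/C2=C/C[C@@H]2C(=C)CC[C@@H]3[C@]4(C)COC(C)(C)O[C@@H]4CC[C@]32C)COC1=O | intermediate
6 | 2-trimethylsilyloxy-3-alkenyl-4-[(14'R)-allyloxy]furan derived from 5 | C=C1CC[C@@H]2[C@]3(C)COC(C)(C)O[C@@H]3CC[C@@]2(C)[C@@H]1/C=C/C1=C(O[Si](C)(C)C)OC=C1O[C@H]2COC(=O)/C2=C/C[C@@H]2C(=C)CC[C@@H]3[C@]4(C)COC(C)(C)O[C@@H]4CC[C@]32C | intermediate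
7 | (12'S,15S)-5-trimethylsilyloxyfuran-3(2H)-one, direct product of the [3,3] shift | C=C1CC[C@@H]2[C@]3(C)COC(C)(C)O[C@@H]3CC[C@@]2(C)[C@@H]1/C=C/C1=C(O[Si](C)(C)C)O[C@@H]([C@@H](C[C@@H]2C(=C)CC[C@@H]3[C@]4(C)COC(C)(C)O[C@@H]4CC[C@]32C)C2=CCOC2=O)C1=O | intermediate
8 | (12'S,15S)-14-hydroxy bis-acetonide (C15–C12'-linked tetronic acid) | C=C1CC[C@@H]2[C@]3(C)COC(C)(C)O[C@@H]3CC[C@@]2(C)[C@@H]1/C=C/C1=C(O)[C@H]([C@@H](C[C@@H]2C(=C)CC[C@@H]3[C@]4(C)COC(C)(C)O[C@@H]4CC[C@]32C)C2=CCOC2=O)OC1=O | intermediate
9 | (12'S,15S)-14-triflyloxy bis-acetonide | C=C1CC[C@@H]2[C@]3(C)COC(C)(C)O[C@@H]3CC[C@@]2(C)[C@@H]1/C=C/C1=C(OS(=O)(=O)C(F)(F)F)[C@H]([C@@H](C[C@@H]2C(=C)CC[C@@H]3[C@]4(C)COC(C)(C)O[C@@H]4CC[C@]32C)C2=CCOC2=O)OC1=O | intermediate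
10 | (12'S,15R)-3,19:3',19'-bis-O-isopropylidene derivative of the target | C=C1CC[C@@H]2[C@]3(C)COC(C)(C)O[C@@H]3CC[C@@]2(C)[C@@H]1/C=C/C1=C[C@H]([C@@H](C[C@@H]2C(=C)CC[C@@H]3[C@]4(C)COC(C)(C)O[C@@H]4CC[C@]32C)C2=CCOC2=O)OC1=O | intermediate
11 | CNP0220272.2, (12'S,15R)-C15–C12'-linked bis-ent-labdane | C=C1CC[C@@H]2[C@](C)(CO)[C@H](O)CC[C@@]2(C)[C@@H]1/C=C/C1=C[C@H]([C@@H](C[C@@H]2C(=C)CC[C@@H]3[C@](C)(CO)[C@H](O)CC[C@]32C)C2=CCOC2=O)OC1=O | target

## Step count and least certain steps

Total step count: 7. Longest linear sequence: 7 steps (1 → 2 → 4 → 5 → 8 → 9 → 10 → 11). Compound 2 enters twice, in steps 2 and 3.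

**Step 4 (key step, new method).**
- The most likely failure is competition of a boat-like transition state. The chair places the C11' methylene beneath the furan ring, and this would erode the facial selection at C15. C12', fixed by the tether, is not affected.
- The second danger is amine-induced 1,4-elimination of the tetronate before the furan forms.
- The fallback keeps the tether idea but uses an acyclic, chelated ketene acetal and known reactions only. It sets out from 2 and comes back at 8.
- Mitsunobu esterification of 2 with (4-methoxybenzyloxy)acetic acid (PPh3, DIAD) would give, with inversion, the (14R)-glycolate ester F1.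
- Chelation-controlled enolisation (KHMDS, TMSCl, THF, −78 °C) and Ireland–Claisen rearrangement on warming would give the α-alkoxy acid F2. The Z-ketene acetal and the chair are the documented preference for glycolates of 2-alkylidenecycloalkanols.
- TMSCHN2 would give the methyl ester F3, and DDQ the α-hydroxy ester F4.
- In parallel, KMnO4 (THF–H2O, 0 °C) would cleave the electron-poor C12=C13 bond of 2 to the C12 aldehyde F5. Malonic acid under deconjugative Knoevenagel conditions (piperidinium acetate, DMSO) would then give the (E)-3-alkenoic acid F6.
- Esterification of F4 with F6 (EDC, DMAP) would give the acyloxy ester F7. Dieckmann cyclisation (KOtBu, THF, 0 °C) would close C13–C14 to give 8.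

**Step 2.**
- The most likely failure is Michael-type self-condensation of the strongly electrophilic dione 3 with its own nucleophilic enol before tautomerisation is complete. Over-oxidation at C13 is a further risk.
- The fallback never passes through an alkylidene dione. It sets out from 2 and comes back at 4.
- The C12 aldehyde F5 and the (E)-3-alkenoic acid F6 are made as described above. F6 is esterified with methyl glycolate (EDC, DMAP) to the glycolyl diester F8.
- Dieckmann cyclisation (KOtBu, THF) builds the tetronic acid ring of 4 from the open chain.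

**Step 3.**
- The most likely failure is loss of the activated C14' oxygen by 1,4-elimination toward C11', or allylic attack of the bulky nucleophile at C12', because the tetronate of 4 is hindered and only moderately nucleophilic.
- The fallback forms the other C–O bond of the ether. It sets out from 2 and 4 and comes back at 5.
- Inversion of 2 with the small, strong chloroacetic acid (PPh3, DIAD) would give the (14R)-chloroacetate F9. Mild methanolysis (MeOH, cat. Et3N, 0 °C) would give the 14-epi alcohol F10.
- 4 with TsCl and Et3N would give the 4-tosyloxybutenolide F11.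
- Addition–elimination of F10 at C14 of F11 (DABCO, MeCN) would give 5 with retention at C14'.

**Step 6.**
- The most likely failure is hydride transfer beyond the triflate, that is conjugate reduction of the newly formed dienyl lactone. Slow insertion at the doubly flanked C14 would also give time for loss of configuration at C15.
- The fallback replaces the organometallic hydride transfer by a radical chain. It sets out from 9 and comes back at 10.
- LiBr (acetone, 23 °C) would exchange triflate for bromide by addition–elimination to give the 14-bromide F12.
- (Me3Si)3SiH with Et3B/air (toluene, 0 °C) would then reduce the vinyl bromide under neutral conditions to give 10.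

## Further compounds

F1 | step 4 | (14R)-14-O-[(4-methoxybenzyloxy)acetyl]-3,19-O-isopropylidene-14-epi-andrographolide | COc1ccc(COCC(=O)O[C@H]2COC(=O)/C2=C/C[C@@H]2C(=C)CC[C@@H]3[C@]4(C)COC(C)(C)O[C@@H]4CC[C@]32C)cc1
F2 | step 4 | α-(4-methoxybenzyloxy) acid from the Ireland–Claisen shift, C15 and C12' arranged as in 8 | COc1ccc(CO[C@H](C(=O)O)[C@@H](C[C@@H]2C(=C)CC[C@@H]3[C@]4(C)COC(C)(C)O[C@@H]4CC[C@]32C)C2=CCOC2=O)cc1
F3 | step 4 | methyl ester of F2 | COc1ccc(CO[C@H](C(=O)OC)[C@@H](C[C@@H]2C(=C)CC[C@@H]3[C@]4(C)COC(C)(C)O[C@@H]4CC[C@]32C)C2=CCOC2=O)cc1
F4 | step 4 | α-hydroxy methyl ester | O[C@H](C(=O)OC)[C@@H](C[C@@H]1C(=C)CC[C@@H]2[C@]3(C)COC(C)(C)O[C@@H]3CC[C@]21C)C1=CCOC1=O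
F5 | step 4 | 3,19-O-isopropylidene-13,14,15,16-tetranor-ent-labd-8(17)-en-12-al | C=C1CC[C@@H]2[C@]3(C)COC(C)(C)O[C@@H]3CC[C@@]2(C)[C@@H]1CC=O
F6 | step 4 | (E)-4-(decalinyl)but-3-enoic acid (C1–C13, C16 to C20 of the unprimed half) | C=C1CC[C@@H]2[C@]3(C)COC(C)(C)O[C@@H]3CC[C@@]2(C)[C@@H]1/C=C/CC(=O)O
F7 | step 4 | ester of F4 with F6 | C=C1CC[C@@H]2[C@]3(C)COC(C)(C)O[C@@H]3CC[C@@]2(C)[C@@H]1/C=C/CC(=O)O[C@H](C(=O)OC)[C@@H](C[C@@H]2C(=C)CC[C@@H]3[C@]4(C)COC(C)(C)O[C@@H]4CC[C@]32C)C2=CCOC2=O
F8 | step 2 | methoxycarbonylmethyl ester of F6 | C=C1CC[C@@H]2[C@]3(C)COC(C)(C)O[C@@H]3CC[C@@]2(C)[C@@H]1/C=C/CC(=O)OCC(=O)OC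
F9 | step 3 | (14R)-14-O-chloroacetyl-3,19-O-isopropylidene-14-epi-andrographolide | C=C1CC[C@@H]2[C@]3(C)COC(C)(C)O[C@@H]3CC[C@@]2(C)[C@@H]1C/C=C1/C(=O)OC[C@@H]1OC(=O)CCl
F10 | step 3 | (14R)-3,19-O-isopropylidene-14-epi-andrographolide | C=C1CC[C@@H]2[C@]3(C)COC(C)(C)O[C@@H]3CC[C@@]2(C)[C@@H]1C/C=C1/C(=O)OC[C@@H]1O
F11 | step 3 | 14-O-tosyl derivative of 4 (4-tosyloxybutenolide) | C=C1CC[C@@H]2[C@]3(C)COC(C)(C)O[C@@H]3CC[C@@]2(C)[C@@H]1/C=C/C1=C(OS(=O)(=O)c2ccc(C)cc2)COC1=O
F12 | step 6 | 14-bromo bis-acetonide, C15 and C12' arranged as in 9 | C=C1CC[C@@H]2[C@]3(C)COC(C)(C)O[C@@H]3CC[C@@]2(C)[C@@H]1/C=C/C1=C(Br)[C@H]([C@@H](C[C@@H]2C(=C)CC[C@@H]3[C@]4(C)COC(C)(C)O[C@@H]4CC[C@]32C)C2=CCOC2=O)OC1=O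
A1 | alternative 1 | 2-(tert-butyldimethylsilyloxy)furan of 3,19-di-O-acetyl-14-deoxy-11,12-didehydroandrographolide | C=C1CC[C@@H]2[C@](C)(COC(C)=O)[C@H](OC(C)=O)CC[C@@]2(C)[C@@H]1/C=C/C1=C(O[Si](C)(C)C(C)(C)C)OC=C1
A2 | alternative 1 | 3,14,19-tri-O-acetylandrographolide | C=C1CC[C@@H]2[C@](C)(COC(C)=O)[C@H](OC(C)=O)CC[C@@]2(C)[C@@H]1C/C=C1/C(=O)OC[C@H]1OC(C)=O
A3 | alternative 1 | 3,19,3',19'-tetra-O-acetate of 11 | C=C1CC[C@@H]2[C@](C)(COC(C)=O)[C@H](OC(C)=O)CC[C@@]2(C)[C@@H]1/C=C/C1=C[C@H]([C@@H](C[C@@H]2C(=C)CC[C@@H]3[C@](C)(COC(C)=O)[C@H](OC(C)=O)CC[C@]32C)C2=CCOC2=O)OC1=O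
A4 | alternative 2 | mixed (14'R)-allyl furan-2-yl carbonate of the two acetonide halves | C=C1CC[C@@H]2[C@]3(C)COC(C)(C)O[C@@H]3CC[C@@]2(C)[C@@H]1/C=C/C1=C(OC(=O)O[C@H]2COC(=O)/C2=C/C[C@@H]2C(=C)CC[C@@H]3[C@]4(C)COC(C)(C)O[C@@H]4CC[C@]32C)OC=C1
A5 | alternative 3 | (11E)-12-iodo-3,19-O-isopropylidene-13,14,15,16-tetranor-ent-labda-8(17),11-diene | C=C1CC[C@@H]2[C@]3(C)COC(C)(C)O[C@@H]3CC[C@@]2(C)[C@@H]1/C=C/I
A6 | alternative 3 | 3-tributylstannylbutenolide carrying the primed half, C15 and C12' as in 10 | CCCC[Sn](CCCC)(CCCC)C1=C[C@H]([C@@H](C[C@@H]2C(=C)CC[C@@H]3[C@]4(C)COC(C)(C)O[C@@H]4CC[C@]32C)C2=CCOC2=O)OC1=O
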